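**Retrosynthetic overview**
1. The biaryl bond is made last: oxidative phenol coupling of two molecules of (5R,8S)-5-isopropyl-3,8-dimethyl-5,6,7,8-tetrahydronaphthalen-1-ol, ortho carbon of one to para carbon of the other.
2. The monomer comes from a trans-1-isopropyl-4-methyl-2-tetralone by removal of the carbonyl oxygen.
3. The 2-tetralone comes from a 4-hydroxy-3-methylindan-1-one and 1-diazo-2-methylpropane by one-carbon ring expansion (1,2-aryl shift); this makes the six-membered ring and the isopropyl-bearing centre.
4. The indanone comes from (S)-4,7-dimethyldihydrocoumarin (Fries-type acyl shift), which comes from 4,7-dimethylcoumarin (asymmetric conjugate reduction sets the methyl-bearing centre), made from m-cresol and methyl acetoacetate.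
5. Ring order: arene (bought) → lactone ring → cyclopentanone ring → six-membered carbocycle by expansion → biaryl.

Assumption: the biaryl axis is left undefined as in the given SMILES, and each named ligand enantiomer stands for the one that gives the stated configuration (its antipode is used if the observed sense is opposite).

**Step 1**
Reactants: 1 m-cresol (3-methylphenol); 2 methyl acetoacetate (methyl 3-oxobutanoate)
Product: 3 4,7-dimethylcoumarin (4,7-dimethyl-2H-chromen-2-one)
Conditions: conc. H2SO4, 0 °C → rt, 16 h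
Reagents that add atoms: none
Why: Pechmann condensation, in which transesterification is followed by acid-mediated ring closure at the less hindered ortho carbon (para to the methyl group) and dehydration, with no stereocentre formed.

**Step 2**
Reactants: 3 4,7-dimethylcoumarin
Product: 4 (S)-4,7-dimethylchroman-2-one
Conditions: CuCl (5 mol %), NaOt-Bu (5 mol %), (R)-DTBM-SEGPHOS (5.5 mol %), HBpin (1.3 equiv), toluene, rt; aq. NH4Cl
Reagents that add atoms: none
Why: Copper hydride-catalysed asymmetric conjugate reduction (1,4-hydroboration) of a β-substituted unsaturated lactone, in which the bisphosphine-bound monovalent copper hydride delivers hydride to one face of C4 and so sets the methyl-bearing centre as S before the boron enolate is protonated on work-up.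

**Step 3**
Reactants: 4 (S)-4,7-dimethylchroman-2-one
Product: 5 (S)-4-hydroxy-3,6-dimethyl-2,3-dihydro-1H-inden-1-one
Conditions: TfOH (neat), 80 °C; ice–water
Reagents that add atoms: none
Why: Fries-type rearrangement (ring-opened acylium ion, then intramolecular Friedel–Crafts acylation), in which only the ring carbon ortho to the side chain can close a five-membered ring, so the acyl group lands meta to the hydroxyl and the existing stereocentre is not involved.

**Step 4**
Reactants: 6 isobutyraldehyde (2-methylpropanal)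
Product: 7 (E)-4-methyl-N'-(2-methylpropylidene)benzenesulfonohydrazide
Conditions: TsNHNH2, MeOH, rt
Reagents that add atoms: p-toluenesulfonohydrazide, Cc1ccc(cc1)S(=O)(=O)NN
Why: Hydrazone condensation of an aldehyde with a sulfonyl hydrazide, which gives a crystalline product without any stereocentre.

**Step 5**
Reactants: 7 (E)-4-methyl-N'-(2-methylpropylidene)benzenesulfonohydrazide
Product: 9 1-diazo-2-methylpropane, via hydrazone sodium salt 8 (not isolated)
Conditions: NaOMe, MeOH, rt; evaporate to dryness; 90–110 °C, 0.1 mmHg, distillate condensed into toluene at −78 °C, titrated and used at once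
Reagents that add atoms: none
Why: Bamford–Stevens reaction run as a vacuum pyrolysis, in which the sulfonylhydrazone anion loses sulfinate and the volatile non-stabilised diazoalkane distils out before it can decompose.

**Step 6**
Reactants: 5 (S)-4-hydroxy-3,6-dimethyl-2,3-dihydro-1H-inden-1-one; 9 1-diazo-2-methylpropane
Product: 12 (1R,4S)-5-hydroxy-1-isopropyl-4,7-dimethyl-3,4-dihydronaphthalen-2(1H)-one, via indanone TMS ether 10 (not isolated), via tetralone TMS ether 11 (not isolated)
Conditions: HMDS (0.6 equiv), TMSOTf (1 mol %), CH2Cl2, rt, evaporate; Sc(OTf)3 (10 mol %), Ph-PyBOX (12 mol %, as whichever enantiomer delivers the (1R,4S)-tetralone), 9 (1.5 equiv, slow addition), toluene, −78 → −20 °C; citric acid, MeOH, rt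
Reagents that add atoms: none
Why: Proposed new method: a chiral trivalent scandium triflate–PyBOX Lewis acid activates the transiently silylated aryl ketone, the diazoalkane adds to the carbonyl face anti to the C3 methyl with the catalyst fixing the orientation of its isopropyl group, and the anti-periplanar aryl carbon migrates with loss of N2 (Tiffeneau–Demjanov-type 1,2-shift) so that the five-membered ring becomes the β-tetralone with the new benzylic centre R (trans to the methyl, which is also the more stable pseudo-diaxial epimer); the closest known chemistry is the Sc(OTf)3-catalysed homologation of cycloalkanones with substituted diazomethanes and its enantioselective version with aryldiazomethanes, not yet shown for a benzo-fused ketone with aryl migration or for catalyst-controlled insertion of an α-branched alkyldiazomethane.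

**Step 7**
Reactants: 12 (1R,4S)-5-hydroxy-1-isopropyl-4,7-dimethyl-3,4-dihydronaphthalen-2(1H)-one
Product: 14 (5R,8S)-5-isopropyl-3,8-dimethyl-5,6,7,8-tetrahydronaphthalen-1-ol, via tetralone tosylhydrazone 13 (not isolated)
Conditions: TsNHNH2, MeOH, 40 °C, evaporate; catecholborane (3 equiv), CHCl3, 0 °C; NaOAc·3H2O, reflux
Reagents that add atoms: none
Why: Reductive deoxygenation of a ketone through its tosylhydrazone (hydride addition to C=N, loss of sulfinate and extrusion of N2 from the diazene), whose near-neutral conditions leave both benzylic stereocentres as set.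

**Step 8**
Reactants: 14 (5R,8S)-5-isopropyl-3,8-dimethyl-5,6,7,8-tetrahydronaphthalen-1-ol (two molecules)
Product: 15 (5R,8S)-2-[(5S,8R)-4-hydroxy-8-isopropyl-2,5-dimethyl-5,6,7,8-tetrahydronaphthalen-1-yl]-5-isopropyl-3,8-dimethyl-5,6,7,8-tetrahydronaphthalen-1-ol (target)
Conditions: CrCl(salen) (10 mol %; salen = (R,R)-N,N'-bis(3,5-di-tert-butylsalicylidene)cyclohexane-1,2-diamine dianion), O2 (1 atm), 1,2-dichloroethane, 80 °C
Reagents that add atoms: none
Why: Catalytic aerobic oxidative phenol coupling, in which the phenoxyl bound to trivalent chromium bonds through its open ortho carbon to the para carbon of a second phenol (para–para union would crowd both isopropyl-bearing rings onto one axis) and tautomerisation restores both phenols without touching the four stereocentres.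

**Compound list**
1 | m-cresol (3-methylphenol) | Cc1cccc(O)c1 | starting material
2 | methyl acetoacetate | COC(=O)CC(C)=O | starting material
3 | 4,7-dimethylcoumarin | Cc1ccc2c(C)cc(=O)oc2c1 | intermediate
4 | (S)-4,7-dimethylchroman-2-one | C[C@H]1CC(=O)Oc2cc(C)ccc21 | intermediate
5 | (S)-4-hydroxy-3,6-dimethyl-2,3-dihydro-1H-inden-1-one | C[C@H]1CC(=O)c2cc(C)cc(O)c21 | intermediate
6 | isobutyraldehyde | CC(C)C=O | starting material
7 | (E)-4-methyl-N'-(2-methylpropylidene)benzenesulfonohydrazide | CC(C)/C=N/NS(=O)(=O)c1ccc(C)cc1 | intermediate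
8 | sodium salt of 7 (hydrazone sodium salt) | CC(C)C=N[N-]S(=O)(=O)c1ccc(C)cc1.[Na+] | intermediate
9 | 1-diazo-2-methylpropane | CC(C)C=[N+]=[N-] | intermediate
10 | (S)-3,6-dimethyl-4-(trimethylsilyloxy)-2,3-dihydro-1H-inden-1-one (indanone TMS ether) | C[C@H]1CC(=O)c2cc(C)cc(O[Si](C)(C)C)c21 | intermediate
11 | (1R,4S)-1-isopropyl-4,7-dimethyl-5-(trimethylsilyloxy)-3,4-dihydronaphthalen-2(1H)-one (tetralone TMS ether) | Cc1cc2c(c(O[Si](C)(C)C)c1)[C@@H](C)CC(=O)[C@@H]2C(C)C | intermediate
12 | (1R,4S)-5-hydroxy-1-isopropyl-4,7-dimethyl-3,4-dihydronaphthalen-2(1H)-one | Cc1cc2c(c(O)c1)[C@@H](C)CC(=O)[C@@H]2C(C)C | intermediate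
13 | N'-[(1R,4S)-5-hydroxy-1-isopropyl-4,7-dimethyl-3,4-dihydronaphthalen-2(1H)-ylidene]-4-methylbenzenesulfonohydrazide (tetralone tosylhydrazone) | Cc1cc2c(c(O)c1)[C@@H](C)CC(=NNS(=O)(=O)c1ccc(C)cc1)[C@@H]2C(C)C | intermediate
14 | (5R,8S)-5-isopropyl-3,8-dimethyl-5,6,7,8-tetrahydronaphthalen-1-ol | Cc1cc2c(c(O)c1)[C@@H](C)CC[C@@H]2C(C)C | intermediate
15 | (5R,8S)-2-[(5S,8R)-4-hydroxy-8-isopropyl-2,5-dimethyl-5,6,7,8-tetrahydronaphthalen-1-yl]-5-isopropyl-3,8-dimethyl-5,6,7,8-tetrahydronaphthalen-1-ol | Cc1cc2c(c(O)c1-c1c(C)cc(O)c3c1[C@@H](C(C)C)CC[C@@H]3C)[C@@H](C)CC[C@@H]2C(C)C | target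

**Step count**
Total: 8 steps. Longest linear sequence: 6 steps (1, 2, 3, 6, 7, 8).

**Three steps most likely to fail**

Step 6 (the proposed ring expansion). The risks are O-alkylation if silylation is incomplete, migration of the CH2 group instead of the aryl carbon, a second insertion into the more electrophilic product ketone, and low diastereocontrol. The fallback uses known chemistry and sets out from 5. TBSCl and imidazole in DMF give (S)-4-(tert-butyldimethylsilyloxy)-3,6-dimethyl-2,3-dihydro-1H-inden-1-one F3. The ylide from isobutyltriphenylphosphonium bromide F4 (made from 1-bromo-2-methylpropane and PPh3 in refluxing toluene) and KOt-Bu in THF converts F3 in a Wittig reaction into (S)-tert-butyl{[3,6-dimethyl-1-(2-methylpropylidene)-2,3-dihydro-1H-inden-4-yl]oxy}dimethylsilane F5 as an E/Z mixture. The trivalent iodine reagent PhI(OH)OTs in 95% MeOH at rt then effects the known oxidative 1,2-aryl shift ring expansion of the exocyclic alkene to (4S)-5-(tert-butyldimethylsilyloxy)-1-isopropyl-4,7-dimethyl-3,4-dihydronaphthalen-2(1H)-one F6, a mixture at C1. Bu4NF in THF removes the silyl group and equilibrates C1 towards the trans epimer, which is purified and comes back to the route at 12.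

Step 8 (oxidative coupling). The risk is a mixture of ortho–ortho, ortho–para and para–para dimers and diaryl ethers. The fallback sets out from 14 and builds the bond by cross-coupling. MOMCl and i-Pr2NEt in CH2Cl2 give (5R,8S)-5-isopropyl-1-(methoxymethoxy)-3,8-dimethyl-5,6,7,8-tetrahydronaphthalene F7. Directed ortho-lithiation (s-BuLi, TMEDA, THF, −78 °C) and quenching with i-PrOBpin give 2-[(5R,8S)-5-isopropyl-1-(methoxymethoxy)-3,8-dimethyl-5,6,7,8-tetrahydronaphthalen-2-yl]-4,4,5,5-tetramethyl-1,3,2-dioxaborolane F8. A second portion of 14 with NBS in MeCN at 0 °C gives (5R,8S)-4-bromo-5-isopropyl-3,8-dimethyl-5,6,7,8-tetrahydronaphthalen-1-ol F9. Suzuki–Miyaura coupling of F8 with F9 (Pd(OAc)2, SPhos, K3PO4, toluene/H2O, 100 °C, zerovalent palladium formed in the flask) gives the mono-MOM ether of the target F10, and HCl in MeOH comes back to the route at 15.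

Step 3 (Fries-type rearrangement). The risk is partial racemisation of the benzylic centre or a low yield in hot TfOH. The fallback sets out from 4. Ring-opening O-methylation (aq. NaOH, Me2SO4, 40 °C, then HCl) gives (S)-3-(2-methoxy-4-methylphenyl)butanoic acid F1. Friedel–Crafts acylation with Eaton's reagent (P2O5 in MsOH, 50 °C) gives (S)-4-methoxy-3,6-dimethyl-2,3-dihydro-1H-inden-1-one F2. BBr3 in CH2Cl2 (−78 → 0 °C) cleaves the methyl ether and comes back to the route at 5.

**Further compounds**
F1 | step 3 | (S)-3-(2-methoxy-4-methylphenyl)butanoic acid | C[C@@H](CC(=O)O)c1ccc(C)cc1OC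
F2 | step 3 | (S)-4-methoxy-3,6-dimethyl-2,3-dihydro-1H-inden-1-one | C[C@H]1CC(=O)c2cc(C)cc(OC)c21
F3 | step 6 | (S)-4-(tert-butyldimethylsilyloxy)-3,6-dimethyl-2,3-dihydro-1H-inden-1-one | C[C@H]1CC(=O)c2cc(C)cc(O[Si](C)(C)C(C)(C)C)c21
F4 | step 6 | isobutyltriphenylphosphonium bromide | CC(C)C[P+](c1ccccc1)(c1ccccc1)c1ccccc1.[Br-]
F5 | step 6 | (S)-tert-butyl{[3,6-dimethyl-1-(2-methylpropylidene)-2,3-dihydro-1H-inden-4-yl]oxy}dimethylsilane | C[C@H]1CC(=CC(C)C)c2cc(C)cc(O[Si](C)(C)C(C)(C)C)c21
F6 | step 6 | (4S)-5-(tert-butyldimethylsilyloxy)-1-isopropyl-4,7-dimethyl-3,4-dihydronaphthalen-2(1H)-one | Cc1cc2c(c(O[Si](C)(C)C(C)(C)C)c1)[C@@H](C)CC(=O)C2C(C)C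
F7 | step 8 | (5R,8S)-5-isopropyl-1-(methoxymethoxy)-3,8-dimethyl-5,6,7,8-tetrahydronaphthalene | Cc1cc2c(c(OCOC)c1)[C@@H](C)CC[C@@H]2C(C)C
F8 | step 8 | 2-[(5R,8S)-5-isopropyl-1-(methoxymethoxy)-3,8-dimethyl-5,6,7,8-tetrahydronaphthalen-2-yl]-4,4,5,5-tetramethyl-1,3,2-dioxaborolane | Cc1cc2c(c(OCOC)c1B1OC(C)(C)C(C)(C)O1)[C@@H](C)CC[C@@H]2C(C)C
F9 | step 8 | (5R,8S)-4-bromo-5-isopropyl-3,8-dimethyl-5,6,7,8-tetrahydronaphthalen-1-ol | Cc1c(Br)c2c(c(O)c1)[C@@H](C)CC[C@@H]2C(C)C
F10 | step 8 | (5S,8R)-8-isopropyl-4-[(5R,8S)-5-isopropyl-1-(methoxymethoxy)-3,8-dimethyl-5,6,7,8-tetrahydronaphthalen-2-yl]-3,5-dimethyl-5,6,7,8-tetrahydronaphthalen-1-ol | Cc1cc2c(c(OCOC)c1-c1c(C)cc(O)c3c1[C@@H](C(C)C)CC[C@@H]3C)[C@@H](C)CC[C@@H]2C(C)C
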